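The route rests on opening the dimethylpyran ring that is fused to ring B across C3'–C4'. Its ring oxygen on C4' and the benzylic CH2 on C3' are read as an ortho-quinone methide, and the remaining CH2–C(CH3)2 unit as isobutene. A single thermal operation dehydrates a salicyl alcohol and adds the alkene in a hetero-Diels–Alder reaction, forming the CH2–CH2 and O–C(CH3)2 bonds and closing the pyran. The precursor is a phenol bearing the ortho hydroxymethyl group, a silylated hydroxymethyl group (the later C2' prenyl), a para bromine (the later C1') and an O-methyl group (the later C5' hydroxyl). Ring A enters as a reverse-prenylated acetophenone; Algar–Flynn–Oyamada oxidation closes ring C.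

Key step: step 5

Remark: compounds 1, 8, 12, 18 and 19 are taken as purchasable (18 dried to the anhydrous form, 12 as a THF solution); the target is achiral, and the only chiral species (21 and 25) are racemic and transient.

Step 1
Reactants: 1 2-bromo-5-hydroxy-4-methoxybenzaldehyde
Product: 2 4-bromo-5-(hydroxymethyl)-2-methoxyphenol
Conditions: NaBH4, MeOH, 0 °C
Reagents that add atoms: none
Why: Carbonyl reduction by borohydride (hydride addition) converts the aldehyde into the benzylic alcohol without touching the aryl bromide, the methyl ether or the phenol.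

Step 2
Reactants: 2 4-bromo-5-(hydroxymethyl)-2-methoxyphenol
Product: 4 4-bromo-5-(tert-butyldimethylsilyloxymethyl)-2-methoxyphenol, via bis-silyl ether 3 (not isolated)
Conditions: TBSCl (2.3 equiv), imidazole, DMF, 23 °C; then K2CO3, MeOH, 23 °C
Reagents that add atoms: tert-butyldimethylsilyl chloride, CC(C)(C)[Si](C)(C)Cl
Why: Silyl ether formation at both hydroxyl groups followed by base-catalysed methanolysis, which removes an aryl silyl ether far faster than an alkyl one because phenoxide is the better leaving group, should leave only the benzylic TBS ether (protection with selective desilylation).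

Step 3
Reactants: 4 4-bromo-5-(tert-butyldimethylsilyloxymethyl)-2-methoxyphenol
Product: 6 5-bromo-6-(tert-butyldimethylsilyloxymethyl)-2-hydroxy-3-methoxybenzaldehyde, via magnesium hydroxymethylphenoxide 5 (not isolated)
Conditions: MgCl2, Et3N, (CH2O)n, THF, reflux; then cold 1 M HCl
Reagents that add atoms: paraformaldehyde (formaldehyde), C=O
Why: Magnesium-mediated ortho-formylation of a phenol (Casnati–Skattebøl reaction): the chloromagnesium phenoxide delivers formaldehyde through a chelate to the single free ortho position and a second formaldehyde oxidises the benzylic alkoxide 5 by Oppenauer-type hydride transfer, so the second benzylic carbon enters already differentiated from the first.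

Step 4
Reactants: 6 5-bromo-6-(tert-butyldimethylsilyloxymethyl)-2-hydroxy-3-methoxybenzaldehyde
Product: 7 4-bromo-3-(tert-butyldimethylsilyloxymethyl)-2-(hydroxymethyl)-6-methoxyphenol
Conditions: NaBH4, THF/MeOH, 0 °C
Reagents that add atoms: none
Why: Borohydride reduction of the salicylaldehyde gives the ortho-hydroxybenzyl alcohol under cold, weakly basic conditions in which neither silyl migration nor loss of water is expected.

Step 5
Reactants: 7 4-bromo-3-(tert-butyldimethylsilyloxymethyl)-2-(hydroxymethyl)-6-methoxyphenol; 8 isobutene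
Product: 10 6-bromo-5-(tert-butyldimethylsilyloxymethyl)-8-methoxy-2,2-dimethylchroman, via ortho-quinone methide 9 (not isolated)
Conditions: isobutene (condensed, large excess), toluene, sealed steel autoclave, 170 °C
Reagents that add atoms: none
Why: Heating expels water from the ortho-hydroxybenzyl alcohol (1,4-elimination) and gives the ortho-quinone methide 9, an electron-poor 1-oxadiene that undergoes an inverse-electron-demand hetero-Diels–Alder reaction with the alkene, the regained aromaticity of the benzene ring driving the addition. The closest known reaction type is the thermal cycloaddition of salicyl-alcohol-derived quinone methides with 1,1-disubstituted alkenes to 2,2-dialkylchromans. The pyran ring closes by an intermolecular (4+2) cycloaddition in which the C4–C3 and O1–C2 bonds form in one asynchronous step, so no separate ring-closing event is needed. No stereocentre arises because C2 carries two methyl groups. The step needs regioselectivity and chemoselectivity: the polarised quinone methide is attacked at its exocyclic CH2 by the unsubstituted terminus of isobutene, so that positive charge develops on the tertiary carbon and is taken up by the phenolic oxygen, while the large excess of alkene should outrun dimerisation. The silyl cap on the neighbouring CH2O group denies the quinone methide an internal hydroxyl nucleophile, and the aryl bromide and the methyl ether are inert at this temperature.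

Step 6
Reactants: 10 6-bromo-5-(tert-butyldimethylsilyloxymethyl)-8-methoxy-2,2-dimethylchroman
Product: 11 6-bromo-5-(bromomethyl)-8-methoxy-2,2-dimethylchroman
Conditions: Ph3PBr2, CH2Cl2, 0 to 23 °C
Reagents that add atoms: triphenylphosphine dibromide, BrP(Br)(c1ccccc1)(c1ccccc1)c1ccccc1
Why: Direct conversion of a silyl ether into a bromide (Appel-type substitution): the ether oxygen attacks phosphorus, the silyl group leaves as the silyl bromide and bromide displaces triphenylphosphine oxide from the activated benzylic carbon, under neutral conditions that spare the tertiary chroman ether.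

Step 7
Reactants: 11 6-bromo-5-(bromomethyl)-8-methoxy-2,2-dimethylchroman; 12 2-methylprop-1-enylmagnesium bromide
Product: 13 6-bromo-8-methoxy-2,2-dimethyl-5-(3-methylbut-2-enyl)chroman
Conditions: CuI (10 mol %), THF, −30 to 0 °C
Reagents that add atoms: none
Why: Copper-catalysed cross-coupling of an alkenyl Grignard reagent with a benzylic bromide: the organocopper formed in the flask substitutes at the sp3 carbon far faster than it touches the aryl bromide, and joining a vinyl carbon to the benzylic CH2 gives the prenyl group with no allylic transposition.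

Step 8
Reactants: 13 6-bromo-8-methoxy-2,2-dimethyl-5-(3-methylbut-2-enyl)chroman
Product: 14 6-bromo-2,2-dimethyl-5-(3-methylbut-2-enyl)chroman-8-ol
Conditions: NaSEt, DMF, 120 °C; then aq. NH4Cl
Reagents that add atoms: none
Why: Nucleophilic O-demethylation: the thiolate attacks the methyl carbon in an SN2 reaction that the tertiary alkyl–oxygen bond of the chroman, the alkene and the unactivated aryl bromide cannot undergo, so the inert spectator of the key step is removed without any Lewis acid.

Step 9
Reactants: 14 6-bromo-2,2-dimethyl-5-(3-methylbut-2-enyl)chroman-8-ol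
Product: 15 6-bromo-8-(methoxymethoxy)-2,2-dimethyl-5-(3-methylbut-2-enyl)chroman
Conditions: MOMCl, i-Pr2NEt, CH2Cl2, 0 to 23 °C
Reagents that add atoms: chloromethyl methyl ether, COCCl
Why: O-Alkylation of the phenol with an α-chloro ether under amine base (MOM protection) installs an acetal that survives organolithium, hydroxide and alkaline peroxide and leaves with dilute acid at the end.

Step 10
Reactants: 15 6-bromo-8-(methoxymethoxy)-2,2-dimethyl-5-(3-methylbut-2-enyl)chroman
Product: 17 8-(methoxymethoxy)-2,2-dimethyl-5-(3-methylbut-2-enyl)chroman-6-carbaldehyde, via aryllithium 16 (not isolated)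
Conditions: n-BuLi, THF, −78 °C; DMF, −78 to 0 °C; then H2O
Reagents that add atoms: N,N-dimethylformamide, CN(C)C=O
Why: Bromine–lithium exchange at −78 °C, much faster than deprotonation of the benzylic–allylic CH2, followed by Bouveault formylation with DMF gives the aldehyde after collapse of the hemiaminal alkoxide on work-up.

Step 11
Reactants: 18 2,4,6-trihydroxyacetophenone; 19 prenyl bromide
Product: 20 1-[2,6-dihydroxy-4-(3-methylbut-2-enyloxy)phenyl]ethanone
Conditions: K2CO3 (1.1 equiv), acetone, reflux
Reagents that add atoms: none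
Why: Williamson ether synthesis: the C4 hydroxyl, para to the acetyl group and not held in a hydrogen bond, is the most acidic and its phenoxide is O-alkylated first, so one equivalent of halide in an aprotic medium should favour the mono-ether.

Step 12
Reactants: 20 1-[2,6-dihydroxy-4-(3-methylbut-2-enyloxy)phenyl]ethanone
Product: 22 1-[2,4,6-trihydroxy-3-(2-methylbut-3-en-2-yl)phenyl]ethanone, via ortho-dienone 21 (not isolated)
Conditions: N,N-diethylaniline, 190 °C, argon, short reaction time
Reagents that add atoms: none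
Why: Aromatic Claisen rearrangement: the [3,3]-sigmatropic shift moves the allyl unit with inversion onto an ortho carbon (the two ortho positions are equivalent and the para position is blocked by the acetyl group), and tautomerisation of dienone 21 erases its transient stereocentre and restores the phenol, while the basic solvent suppresses acid-catalysed cyclisation.

Step 13
Reactants: 22 1-[2,4,6-trihydroxy-3-(2-methylbut-3-en-2-yl)phenyl]ethanone
Product: 23 1-[2-hydroxy-4,6-bis(methoxymethoxy)-3-(2-methylbut-3-en-2-yl)phenyl]ethanone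
Conditions: MOMCl (2.2 equiv), i-Pr2NEt, CH2Cl2, 0 °C
Reagents that add atoms: chloromethyl methyl ether, COCCl
Why: MOM ether formation (alkylation with an α-chloro ether): the C4 hydroxyl and the less hindered C6 hydroxyl should react, whereas the C2 hydroxyl, wedged between the acetyl group and the quaternary carbon and hydrogen-bonded to the carbonyl, should stay free.

Step 14
Reactants: 23 1-[2-hydroxy-4,6-bis(methoxymethoxy)-3-(2-methylbut-3-en-2-yl)phenyl]ethanone; 17 8-(methoxymethoxy)-2,2-dimethyl-5-(3-methylbut-2-enyl)chroman-6-carbaldehyde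
Product: 24 (E)-1-[2-hydroxy-4,6-bis(methoxymethoxy)-3-(2-methylbut-3-en-2-yl)phenyl]-3-[8-(methoxymethoxy)-2,2-dimethyl-5-(3-methylbut-2-enyl)chroman-6-yl]prop-2-en-1-one
Conditions: KOH, EtOH/H2O, 23 °C
Reagents that add atoms: none
Why: Claisen–Schmidt condensation: the enolate of the methyl ketone adds to the non-enolisable aldehyde and E1cB dehydration gives the (E)-enone under thermodynamic control, conditions under which the isolated alkenes do not migrate.

Step 15
Reactants: 24 the (E)-chalcone of step 14
Product: 26 3-hydroxy-5,7-bis(methoxymethoxy)-2-[8-(methoxymethoxy)-2,2-dimethyl-5-(3-methylbut-2-enyl)chroman-6-yl]-8-(2-methylbut-3-en-2-yl)chromen-4-one, via dihydroflavonol 25 (not isolated)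
Conditions: 30% H2O2, NaOH, MeOH/THF, 0 to 23 °C
Reagents that add atoms: hydrogen peroxide, OO
Why: Algar–Flynn–Oyamada reaction: hydroperoxide attacks only the electron-poor enone, the 2'-phenoxide closes ring C at the β-carbon to the racemic trans-3-hydroxyflavanone 25, whose two stereocentres vanish when excess alkaline peroxide dehydrogenates it to the flavonol; the isolated alkenes are inert to nucleophilic peroxide.

Step 16
Reactants: 26 the tris-MOM flavonol of step 15
Product: 27 broussoflavonol E
Conditions: HCl (3 M aq.), MeOH, 45 °C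
Reagents that add atoms: none
Why: Acid-catalysed acetal exchange with methanol removes all three MOM groups, and dilute acid at mild temperature should spare the tertiary chroman ether, the prenyl group (which has no neighbouring hydroxyl) and the monosubstituted vinyl group.

Compound list

1 | 2-bromo-5-hydroxy-4-methoxybenzaldehyde | COc1cc(Br)c(C=O)cc1O | starting material
2 | 4-bromo-5-(hydroxymethyl)-2-methoxyphenol | COc1cc(Br)c(CO)cc1O | intermediate
3 | tert-butyl{[2-bromo-5-(tert-butyldimethylsilyloxy)-4-methoxyphenyl]methoxy}dimethylsilane | COc1cc(Br)c(CO[Si](C)(C)C(C)(C)C)cc1O[Si](C)(C)C(C)(C)C | intermediate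
4 | 4-bromo-5-(tert-butyldimethylsilyloxymethyl)-2-methoxyphenol | COc1cc(Br)c(CO[Si](C)(C)C(C)(C)C)cc1O | intermediate
5 | chloromagnesium 4-bromo-3-(tert-butyldimethylsilyloxymethyl)-2-(hydroxymethyl)-6-methoxyphenoxide | COc1cc(Br)c(CO[Si](C)(C)C(C)(C)C)c(CO)c1O[Mg]Cl | intermediate
6 | 5-bromo-6-(tert-butyldimethylsilyloxymethyl)-2-hydroxy-3-methoxybenzaldehyde | COc1cc(Br)c(CO[Si](C)(C)C(C)(C)C)c(C=O)c1O | intermediate
7 | 4-bromo-3-(tert-butyldimethylsilyloxymethyl)-2-(hydroxymethyl)-6-methoxyphenol | COc1cc(Br)c(CO[Si](C)(C)C(C)(C)C)c(CO)c1O | intermediate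
8 | isobutene (2-methylpropene) | C=C(C)C | starting material
9 | 4-bromo-5-(tert-butyldimethylsilyloxymethyl)-2-methoxy-6-methylidenecyclohexa-2,4-dien-1-one | C=C1C(=O)C(OC)=CC(Br)=C1CO[Si](C)(C)C(C)(C)C | intermediate
10 | 6-bromo-5-(tert-butyldimethylsilyloxymethyl)-8-methoxy-2,2-dimethylchroman | COc1cc(Br)c(CO[Si](C)(C)C(C)(C)C)c2c1OC(C)(C)CC2 | intermediate
11 | 6-bromo-5-(bromomethyl)-8-methoxy-2,2-dimethylchroman | COc1cc(Br)c(CBr)c2c1OC(C)(C)CC2 | intermediate
12 | 2-methylprop-1-enylmagnesium bromide | CC(C)=C[Mg]Br | starting material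
13 | 6-bromo-8-methoxy-2,2-dimethyl-5-(3-methylbut-2-enyl)chroman | COc1cc(Br)c(CC=C(C)C)c2c1OC(C)(C)CC2 | intermediate
14 | 6-bromo-2,2-dimethyl-5-(3-methylbut-2-enyl)chroman-8-ol | Oc1cc(Br)c(CC=C(C)C)c2c1OC(C)(C)CC2 | intermediate
15 | 6-bromo-8-(methoxymethoxy)-2,2-dimethyl-5-(3-methylbut-2-enyl)chroman | COCOc1cc(Br)c(CC=C(C)C)c2c1OC(C)(C)CC2 | intermediate
16 | [8-(methoxymethoxy)-2,2-dimethyl-5-(3-methylbut-2-enyl)chroman-6-yl]lithium | COCOc1cc([Li])c(CC=C(C)C)c2c1OC(C)(C)CC2 | intermediate
17 | 8-(methoxymethoxy)-2,2-dimethyl-5-(3-methylbut-2-enyl)chroman-6-carbaldehyde | COCOc1cc(C=O)c(CC=C(C)C)c2c1OC(C)(C)CC2 | intermediate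
18 | 2,4,6-trihydroxyacetophenone | CC(=O)c1c(O)cc(O)cc1O | starting material
19 | prenyl bromide (1-bromo-3-methylbut-2-ene) | CC(C)=CCBr | starting material
20 | 1-[2,6-dihydroxy-4-(3-methylbut-2-enyloxy)phenyl]ethanone | CC(=O)c1c(O)cc(OCC=C(C)C)cc1O | intermediate
21 | 4-acetyl-3,5-dihydroxy-6-(2-methylbut-3-en-2-yl)cyclohexa-2,4-dien-1-one (racemic) | CC(=O)C1=C(O)C(C(C)(C)C=C)C(=O)C=C1O | intermediate
22 | 1-[2,4,6-trihydroxy-3-(2-methylbut-3-en-2-yl)phenyl]ethanone | CC(=O)c1c(O)cc(O)c(C(C)(C)C=C)c1O | intermediate
23 | 1-[2-hydroxy-4,6-bis(methoxymethoxy)-3-(2-methylbut-3-en-2-yl)phenyl]ethanone | CC(=O)c1c(OCOC)cc(OCOC)c(C(C)(C)C=C)c1O | intermediate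
24 | (E)-1-[2-hydroxy-4,6-bis(methoxymethoxy)-3-(2-methylbut-3-en-2-yl)phenyl]-3-[8-(methoxymethoxy)-2,2-dimethyl-5-(3-methylbut-2-enyl)chroman-6-yl]prop-2-en-1-one | C=CC(C)(C)c1c(O)c(C(=O)/C=C/c2cc(OCOC)c3c(c2CC=C(C)C)CCC(C)(C)O3)c(OCOC)cc1OCOC | intermediate
25 | rac-(2R,3R)-3-hydroxy-5,7-bis(methoxymethoxy)-2-[8-(methoxymethoxy)-2,2-dimethyl-5-(3-methylbut-2-enyl)chroman-6-yl]-8-(2-methylbut-3-en-2-yl)chroman-4-one (trans, one enantiomer drawn) | C=CC(C)(C)c1c(OCOC)cc(OCOC)c2c1O[C@H](c1cc(OCOC)c3c(c1CC=C(C)C)CCC(C)(C)O3)[C@@H](O)C2=O | intermediate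
26 | 3-hydroxy-5,7-bis(methoxymethoxy)-2-[8-(methoxymethoxy)-2,2-dimethyl-5-(3-methylbut-2-enyl)chroman-6-yl]-8-(2-methylbut-3-en-2-yl)chromen-4-one | C=CC(C)(C)c1c(OCOC)cc(OCOC)c2c(=O)c(O)c(-c3cc(OCOC)c4c(c3CC=C(C)C)CCC(C)(C)O4)oc12 | intermediate
27 | broussoflavonol E, 3,5,7-trihydroxy-2-[8-hydroxy-2,2-dimethyl-5-(3-methylbut-2-enyl)chroman-6-yl]-8-(2-methylbut-3-en-2-yl)chromen-4-one | C=CC(C)(C)c1c(O)cc(O)c2c(=O)c(O)c(-c3cc(O)c4c(c3CC=C(C)C)CCC(C)(C)O4)oc12 | target

Total step count: 16. Longest linear sequence: 13 steps (steps 1 to 10, then 14 to 16, from compound 1).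

Steps most likely to fail

Step 5. The quinone methide may be consumed by self-addition to dimers and oligomers or, after silyl migration to the adjacent oxygen, by internal capture, before the unactivated, low-boiling alkene adds. The fallback builds the pyran ring without a quinone methide and sets out from aldehyde 6. A Wittig reaction with Ph3P=CHC(O)CH3 (toluene, 90 °C) should give (E)-4-[5-bromo-6-(tert-butyldimethylsilyloxymethyl)-2-hydroxy-3-methoxyphenyl]but-3-en-2-one F1. Addition of MeMgBr (excess, THF, 0 °C) to the ketone should give (E)-4-[5-bromo-6-(tert-butyldimethylsilyloxymethyl)-2-hydroxy-3-methoxyphenyl]-2-methylbut-3-en-2-ol F2. PPTS in toluene at 60 °C should ionise the tertiary allylic alcohol and close the ether to 6-bromo-5-(tert-butyldimethylsilyloxymethyl)-8-methoxy-2,2-dimethyl-2H-chromene F3. Diimide reduction of the C3–C4 double bond (TsNHNH2, NaOAc, THF/H2O, reflux), which spares the aryl bromide, would come back to the route at chroman 10.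

Step 12. The rearranged phenol may react further in the hot medium: a flanking hydroxyl can add to the vinyl group, the side chain can isomerise by the abnormal Claisen pathway, or the allyl unit can be lost. The fallback never exposes a free phenol to the heat and sets out from ether 20. Acetylation (Ac2O, pyridine, 23 °C) should give 1-[2,6-diacetoxy-4-(3-methylbut-2-enyloxy)phenyl]ethanone F4. Rearrangement in N,N-diethylaniline containing Ac2O and NaOAc at 190 °C should acetylate the new hydroxyl as it forms and give 1-[2,4,6-triacetoxy-3-(2-methylbut-3-en-2-yl)phenyl]ethanone F5. Methanolysis (K2CO3, MeOH, 0 °C) would return to triol 22.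

Step 15. Ring closure may take place through the α-carbon to the five-membered aurone, a pathway favoured by the 6'-alkoxy group and the crowded ring B, or the enone may undergo oxidative cleavage. The fallback supplies the oxidation level of C2 by an acyl donor and sets out from bromide 15 and ketone 23. Aryllithium 16, made as in step 10, would be quenched with ClCO2Me to methyl 8-(methoxymethoxy)-2,2-dimethyl-5-(3-methylbut-2-enyl)chroman-6-carboxylate F6. Claisen condensation of the enolate of 23 with this ester (LiN(SiMe3)2, THF, −78 to 23 °C) should give 1-[2-hydroxy-4,6-bis(methoxymethoxy)-3-(2-methylbut-3-en-2-yl)phenyl]-3-[8-(methoxymethoxy)-2,2-dimethyl-5-(3-methylbut-2-enyl)chroman-6-yl]propane-1,3-dione F7. Cyclodehydration (catalytic TsOH, toluene, molecular sieves, 60 °C) should give 5,7-bis(methoxymethoxy)-2-[8-(methoxymethoxy)-2,2-dimethyl-5-(3-methylbut-2-enyl)chroman-6-yl]-8-(2-methylbut-3-en-2-yl)chromen-4-one F8. Deprotonation at C3 with LiN(i-Pr)2 (THF, −78 °C) and trapping with B(OMe)3 should give dimethyl {5,7-bis(methoxymethoxy)-2-[8-(methoxymethoxy)-2,2-dimethyl-5-(3-methylbut-2-enyl)chroman-6-yl]-8-(2-methylbut-3-en-2-yl)-4-oxochromen-3-yl}boronate F9. Its oxidation with NaBO3·4H2O, which leaves the alkenes alone, would come back to the route at flavonol 26.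

Further compounds

F1 | step 5 | (E)-4-[5-bromo-6-(tert-butyldimethylsilyloxymethyl)-2-hydroxy-3-methoxyphenyl]but-3-en-2-one | COc1cc(Br)c(CO[Si](C)(C)C(C)(C)C)c(/C=C/C(C)=O)c1O
F2 | step 5 | (E)-4-[5-bromo-6-(tert-butyldimethylsilyloxymethyl)-2-hydroxy-3-methoxyphenyl]-2-methylbut-3-en-2-ol | COc1cc(Br)c(CO[Si](C)(C)C(C)(C)C)c(/C=C/C(C)(C)O)c1O
F3 | step 5 | 6-bromo-5-(tert-butyldimethylsilyloxymethyl)-8-methoxy-2,2-dimethyl-2H-chromene | COc1cc(Br)c(CO[Si](C)(C)C(C)(C)C)c2c1OC(C)(C)C=C2
F4 | step 12 | 1-[2,6-diacetoxy-4-(3-methylbut-2-enyloxy)phenyl]ethanone | CC(=O)Oc1cc(OCC=C(C)C)cc(OC(C)=O)c1C(C)=O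
F5 | step 12 | 1-[2,4,6-triacetoxy-3-(2-methylbut-3-en-2-yl)phenyl]ethanone | CC(=O)Oc1cc(OC(C)=O)c(C(C)(C)C=C)c(OC(C)=O)c1C(C)=O
F6 | step 15 | methyl 8-(methoxymethoxy)-2,2-dimethyl-5-(3-methylbut-2-enyl)chroman-6-carboxylate | COCOc1cc(C(=O)OC)c(CC=C(C)C)c2c1OC(C)(C)CC2
F7 | step 15 | 1-[2-hydroxy-4,6-bis(methoxymethoxy)-3-(2-methylbut-3-en-2-yl)phenyl]-3-[8-(methoxymethoxy)-2,2-dimethyl-5-(3-methylbut-2-enyl)chroman-6-yl]propane-1,3-dione | C=CC(C)(C)c1c(O)c(C(=O)CC(=O)c2cc(OCOC)c3c(c2CC=C(C)C)CCC(C)(C)O3)c(OCOC)cc1OCOC
F8 | step 15 | 5,7-bis(methoxymethoxy)-2-[8-(methoxymethoxy)-2,2-dimethyl-5-(3-methylbut-2-enyl)chroman-6-yl]-8-(2-methylbut-3-en-2-yl)chromen-4-one | C=CC(C)(C)c1c(OCOC)cc(OCOC)c2c(=O)cc(-c3cc(OCOC)c4c(c3CC=C(C)C)CCC(C)(C)O4)oc12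
F9 | step 15 | dimethyl {5,7-bis(methoxymethoxy)-2-[8-(methoxymethoxy)-2,2-dimethyl-5-(3-methylbut-2-enyl)chroman-6-yl]-8-(2-methylbut-3-en-2-yl)-4-oxochromen-3-yl}boronate | C=CC(C)(C)c1c(OCOC)cc(OCOC)c2c(=O)c(B(OC)OC)c(-c3cc(OCOC)c4c(c3CC=C(C)C)CCC(C)(C)O4)oc12
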